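**Direct plan and its weak points**

A direct plan would build ring A from an open chain. An Evans alkylation would set the side-chain centre, and about ten linear steps would lead to the enoyl chloride A1.
A1 would be dehydrochlorinated to a vinylketene and joined with the siloxyalkyne A2 in a [2+2], 4π-opening and 6π-closure cascade to give the silyloxy dienone A3.
O-Methylation and desilylation of A3 would then move the carbonyl group and give the target.
The weakest points would be:
(a) the ketene cascade that closes ring A: the quaternary C4 would form under the weak bias of the neighbouring methine alone, so an epimer would have to be removed, and the ketene could also add to the allyl alkene;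
(b) the run-up to A1: an auxiliary, two redox changes, an ozonolysis beside an electron-rich arene and a carbinol centre made only to be destroyed would cost ten steps for a simple acid chloride;
(c) the closing carbonyl transposition on A3: a regioselective O-alkylation without close precedent would be asked of the most precious intermediate, which carries an acid-labile tertiary allylic ether.

**Retrosynthetic overview of the new route**

Ring A (C1 carbonyl, C2 allyl, C4 quaternary methoxy carbon, C5 enol ether) is not built but taken from 4-bromoresorcinol. The C4–O bond is formed by oxidative dearomatisation of a phenol whose C1–OH becomes the ketone and whose C5 oxygen is an aryl ether from the start, so no carbonyl transposition is needed.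
A lactamide tether on the C5 oxygen delivers oxygen to C4, so the C4 centre is set by an auxiliary in a cyclic transition state and not by the neighbouring side-chain methine C2′.
The C4–C2′ bond is made earlier by an enantiospecific boronate coupling with a side chain derived from methylisoeugenol. The C2 allyl group arrives by a Claisen rearrangement from O1, which also unmasks the phenol.
No carbocycle is closed; the only new ring is the temporary dioxanone, which is opened to the two methyl ethers. The route has eight steps.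

Key step: step 6

Remark: commercial methylisoeugenol is used as its (E) isomer. The sense of induction in step 6 is set by the lactamide used in step 4, and the route is written for the enantiomer that gives (4R).

Step 1
Reactants: 1 (E)-1,2-dimethoxy-4-(prop-1-en-1-yl)benzene (methylisoeugenol)
Product: 2 (R)-2-[1-(3,4-dimethoxyphenyl)propan-2-yl]-4,4,5,5-tetramethyl-1,3,2-dioxaborolane
Conditions: CuCl (cat.), chiral N-heterocyclic carbene ligand (from its imidazolinium salt; enantiomer that gives the R ester), NaOtBu, B2pin2, MeOH, THF, −50 °C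
Reagents that add atoms: bis(pinacolato)diboron, CC1(C)OB(OC1(C)C)B1OC(C)(C)C(C)(C)O1
Why: Copper-catalysed enantioselective protoboration of a β-alkylstyrene (borylcupration, then protonation by methanol) puts boron on the methyl-bearing carbon because copper takes the benzylic position, and the chiral ligand on copper sets C2′ as R.

Step 2
Reactants: 2 (R)-2-[1-(3,4-dimethoxyphenyl)propan-2-yl]-4,4,5,5-tetramethyl-1,3,2-dioxaborolane; 3 4-bromobenzene-1,3-diol (4-bromoresorcinol)
Product: 6 4-[(2R)-1-(3,4-dimethoxyphenyl)propan-2-yl]benzene-1,3-diol, via 2,4-bis(lithiooxy)phenyllithium 4 (not isolated), via lithium aryl boronate complex 5 (not isolated)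
Conditions: 3, n-BuLi (2 equiv), THF, −78 °C; t-BuLi (2 equiv), −78 °C; 2, −78 to 0 °C; Ph3BiF2, −78 °C to rt; then H2O
Reagents that add atoms: none
Why: Enantiospecific coupling of a secondary boronic ester and a lithiated phenoxide: aryllithium 4 adds to boron, the pentavalent bismuth reagent activates a phenoxide oxygen, the side chain makes a stereoretentive 1,2-shift from boron to C4 and loss of boron rearomatises the ring, so C2′ stays R.

Step 3
Reactants: 6 4-[(2R)-1-(3,4-dimethoxyphenyl)propan-2-yl]benzene-1,3-diol
Product: 7 2-[(2R)-1-(3,4-dimethoxyphenyl)propan-2-yl]-5-(prop-2-en-1-yloxy)phenol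
Conditions: allyl bromide (1 equiv), K2CO3, acetone, rt
Reagents that add atoms: allyl bromide, C=CCBr
Why: Williamson etherification under mild base should take place at the unhindered C1 hydroxyl para to the side chain, the C5 hydroxyl being screened by the ortho secondary alkyl group.

Step 4
Reactants: 7 2-[(2R)-1-(3,4-dimethoxyphenyl)propan-2-yl]-5-(prop-2-en-1-yloxy)phenol; 8 2-hydroxy-N,N-dimethylpropanamide (whichever enantiomer leads to the 4R series in step 6)
Product: 9 2-{2-[(2R)-1-(3,4-dimethoxyphenyl)propan-2-yl]-5-(prop-2-en-1-yloxy)phenoxy}-N,N-dimethylpropanamide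
Conditions: PPh3, diisopropyl azodicarboxylate, toluene, 0 °C to rt
Reagents that add atoms: none
Why: Mitsunobu etherification of the remaining phenol by the secondary alcohol 8 proceeds with SN2 inversion, which turns the carbinol into the aryloxy centre of the tether.

Step 5
Reactants: 9 2-{2-[(2R)-1-(3,4-dimethoxyphenyl)propan-2-yl]-5-(prop-2-en-1-yloxy)phenoxy}-N,N-dimethylpropanamide
Product: 11 2-{2-[(2R)-1-(3,4-dimethoxyphenyl)propan-2-yl]-5-hydroxy-4-(prop-2-en-1-yl)phenoxy}-N,N-dimethylpropanamide, via ortho-dienone 10 (not isolated)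
Conditions: N,N-diethylaniline, 190 °C
Reagents that add atoms: none
Why: Aromatic Claisen rearrangement ([3,3]) through ortho-dienone 10 should deliver the allyl group to C2, the ortho position remote from the bulky tether, and tautomerisation frees the C1 phenol that the key step needs.

Step 6
Reactants: 11 2-{2-[(2R)-1-(3,4-dimethoxyphenyl)propan-2-yl]-5-hydroxy-4-(prop-2-en-1-yl)phenoxy}-N,N-dimethylpropanamide
Product: 13 (8aR)-8a-[(2R)-1-(3,4-dimethoxyphenyl)propan-2-yl]-3-methyl-7-(prop-2-en-1-yl)-3,8a-dihydro-1,4-benzodioxine-2,6-dione, via cyclic iminium ether 12 (not isolated)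
Conditions: PhI(OCOCF3)2, CH2Cl2, −78 to −20 °C; then H2O
Reagents that add atoms: water, O
Why: Ligand exchange of the phenol on trivalent iodine and loss of PhI give a phenoxenium-type species whose para carbon C4 is captured by the amide oxygen of the tether, and the cyclic iminium ether 12 is hydrolysed on work-up to lactone 13. The closest known reaction type is the lactic acid or lactamide tether-directed oxidative dearomatisation of 4-alkylresorcinol monoethers to p-quinol lactones. The 1,4-dioxane ring closes by oxygen capture at C4 (6-exo-trig with respect to the C3=C4 bond) and leaves the cross-conjugated dienone with the enol ether oxygen fixed at C5. The new quaternary centre C4 is controlled by the tether stereocentre: in the boat-like six-membered transition state the side chain on C4 must stand in a flagpole position anti to the incoming oxygen, so the tether methyl takes the bowsprit position away from it, and the hand of the tether is chosen for attack on the face that gives (4R), while the remote C2′ centre should only modulate this. The step needs oxygen attack at C4 in preference to capture at C2 or C6, capture by ring B, or loss of the C2′ hydrogen to a quinone methide; the tether reaches only C4 and C6, C4 is the alkylated para carbon that carries most of the positive charge, and the intramolecular oxygen nucleophile should outrun the other pathways.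

Step 7
Reactants: 13 (8aR)-8a-[(2R)-1-(3,4-dimethoxyphenyl)propan-2-yl]-3-methyl-7-(prop-2-en-1-yl)-3,8a-dihydro-1,4-benzodioxine-2,6-dione
Product: 15 (4R)-4-[(2R)-1-(3,4-dimethoxyphenyl)propan-2-yl]-4-hydroxy-5-methoxy-2-(prop-2-en-1-yl)cyclohexa-2,5-dien-1-one, via ring-opened methyl ester 14 (not isolated)
Conditions: NaOMe (cat.), MeOH, 0 °C to rt
Reagents that add atoms: methanol, CO
Why: Methoxide opens the lactone by transesterification to ester 14 and then exchanges the alkoxy group of the vinylogous ester at C5 by conjugate addition–elimination, the lactate alkoxide being the better leaving group and methanol being in large excess, so the enol ether oxygen stays at C5 and C4 is untouched.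

Step 8
Reactants: 15 (4R)-4-[(2R)-1-(3,4-dimethoxyphenyl)propan-2-yl]-4-hydroxy-5-methoxy-2-(prop-2-en-1-yl)cyclohexa-2,5-dien-1-one
Product: 16 (4R)-4-[(2R)-1-(3,4-dimethoxyphenyl)propan-2-yl]-4,5-dimethoxy-2-(prop-2-en-1-yl)cyclohexa-2,5-dien-1-one (the target)
Conditions: NaH, MeI, THF/DMF, 0 °C to rt
Reagents that add atoms: iodomethane, CI
Why: Williamson methylation of the tertiary sodium alkoxide, the only acidic site of 15, installs the C4 methyl ether without touching either stereocentre.

**Compound list**

1 | (E)-1,2-dimethoxy-4-(prop-1-en-1-yl)benzene (methylisoeugenol) | C/C=C/c1ccc(OC)c(OC)c1 | starting material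
2 | (R)-2-[1-(3,4-dimethoxyphenyl)propan-2-yl]-4,4,5,5-tetramethyl-1,3,2-dioxaborolane | C[C@H](Cc1ccc(OC)c(OC)c1)B1OC(C)(C)C(C)(C)O1 | intermediate
3 | 4-bromobenzene-1,3-diol (4-bromoresorcinol) | Oc1ccc(Br)c(O)c1 | starting material
4 | 2,4-bis(lithiooxy)phenyllithium | [Li]c1ccc(O[Li])cc1O[Li] | intermediate
5 | trilithium salt of the boronate complex formed from 4 by addition to 2 | C[C@H](Cc1ccc(OC)c(OC)c1)[B-]1(OC(C)(C)C(C)(C)O1)c1ccc([O-])cc1[O-].[Li+].[Li+].[Li+] | intermediate
6 | 4-[(2R)-1-(3,4-dimethoxyphenyl)propan-2-yl]benzene-1,3-diol | C[C@H](Cc1ccc(OC)c(OC)c1)c1ccc(O)cc1O | intermediate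
7 | 2-[(2R)-1-(3,4-dimethoxyphenyl)propan-2-yl]-5-(prop-2-en-1-yloxy)phenol | C[C@H](Cc1ccc(OC)c(OC)c1)c1ccc(OCC=C)cc1O | intermediate
8 | 2-hydroxy-N,N-dimethylpropanamide (one enantiomer; drawn without its configuration, as is the tether in 9–14, F5 and F6) | CC(O)C(=O)N(C)C | starting material
9 | 2-{2-[(2R)-1-(3,4-dimethoxyphenyl)propan-2-yl]-5-(prop-2-en-1-yloxy)phenoxy}-N,N-dimethylpropanamide | C[C@H](Cc1ccc(OC)c(OC)c1)c1ccc(OCC=C)cc1OC(C)C(=O)N(C)C | intermediate
10 | 2-({6-[(2R)-1-(3,4-dimethoxyphenyl)propan-2-yl]-3-oxo-4-(prop-2-en-1-yl)cyclohexa-1,5-dien-1-yl}oxy)-N,N-dimethylpropanamide (ortho-dienone; ring carbon bearing the allyl group undefined) | C=CCC1C=C([C@H](C)Cc2ccc(OC)c(OC)c2)C(OC(C)C(=O)N(C)C)=CC1=O | intermediate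
11 | 2-{2-[(2R)-1-(3,4-dimethoxyphenyl)propan-2-yl]-5-hydroxy-4-(prop-2-en-1-yl)phenoxy}-N,N-dimethylpropanamide | C=CCc1cc([C@H](C)Cc2ccc(OC)c(OC)c2)c(OC(C)C(=O)N(C)C)cc1O | intermediate
12 | cyclic iminium ether (N,N-dimethyliminium analogue of lactone 13) as its trifluoroacetate | C=CCC1=C[C@@]2([C@H](C)Cc3ccc(OC)c(OC)c3)OC(=[N+](C)C)C(C)OC2=CC1=O.[O-]C(=O)C(F)(F)F | intermediate
13 | (8aR)-8a-[(2R)-1-(3,4-dimethoxyphenyl)propan-2-yl]-3-methyl-7-(prop-2-en-1-yl)-3,8a-dihydro-1,4-benzodioxine-2,6-dione | C=CCC1=C[C@@]2([C@H](C)Cc3ccc(OC)c(OC)c3)OC(=O)C(C)OC2=CC1=O | intermediate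
14 | methyl 2-({(6R)-6-[(2R)-1-(3,4-dimethoxyphenyl)propan-2-yl]-6-hydroxy-3-oxo-4-(prop-2-en-1-yl)cyclohexa-1,4-dien-1-yl}oxy)propanoate | C=CCC1=C[C@](O)([C@H](C)Cc2ccc(OC)c(OC)c2)C(OC(C)C(=O)OC)=CC1=O | intermediate
15 | (4R)-4-[(2R)-1-(3,4-dimethoxyphenyl)propan-2-yl]-4-hydroxy-5-methoxy-2-(prop-2-en-1-yl)cyclohexa-2,5-dien-1-one | C=CCC1=C[C@](O)([C@H](C)Cc2ccc(OC)c(OC)c2)C(OC)=CC1=O | intermediate
16 | (4R)-4-[(2R)-1-(3,4-dimethoxyphenyl)propan-2-yl]-4,5-dimethoxy-2-(prop-2-en-1-yl)cyclohexa-2,5-dien-1-one | C=CCC1=C[C@](OC)([C@H](C)Cc2ccc(OC)c(OC)c2)C(OC)=CC1=O | target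

**Step count and risks**

Total steps: 8. Longest linear sequence: 8 steps (1 to 16).

The three steps most likely to fail:

Step 2. The triply lithiated resorcinol 4 may form incompletely or stay insoluble, or the boronate complex may not form beside the ortho lithium phenoxide. The same C4–C2′ bond would then be made from 1 and 3 by a Heck arylation (Pd(OAc)2, P(o-tol)3, Et3N, DMF), in which the aryl group adds to the methyl-bearing alkene carbon, to give 4-[(1E)-1-(3,4-dimethoxyphenyl)prop-1-en-2-yl]benzene-1,3-diol F1. C2′ would then be set by asymmetric hydrogenation of the trisubstituted stilbene with an iridium phosphinooxazoline catalyst ([Ir(cod)(PHOX)]BArF, H2, CH2Cl2), which returns to 6.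

Step 6. The facial selectivity may be eroded by a mismatch between the tether and C2′, or the cation may be diverted by ring B or by loss of the C2′ hydrogen. The tether would then be given up from 7, which would be O-methylated (MeI, K2CO3) to 1-[(2R)-1-(3,4-dimethoxyphenyl)propan-2-yl]-2-methoxy-4-(prop-2-en-1-yloxy)benzene F2. Claisen rearrangement would give 4-[(2R)-1-(3,4-dimethoxyphenyl)propan-2-yl]-5-methoxy-2-(prop-2-en-1-yl)phenol F3, and oxidation with PhI(OAc)2 in methanol, where methanol itself adds to C4, would lead directly to 16. This path gives 16 together with its epimer (4S)-4-[(2R)-1-(3,4-dimethoxyphenyl)propan-2-yl]-4,5-dimethoxy-2-(prop-2-en-1-yl)cyclohexa-2,5-dien-1-one F4, which would be separated and recycled to F3 by reduction with zinc in acetic acid.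

Step 5. The allyl group may migrate toward C6, between the two oxygens, or the tether centre may suffer at the high temperature. The allyl ether of 9 would then be cleaved with zerovalent palladium (Pd(PPh3)4, morpholine) to 2-{2-[(2R)-1-(3,4-dimethoxyphenyl)propan-2-yl]-5-hydroxyphenoxy}-N,N-dimethylpropanamide F5. Bromination with N-bromosuccinimide ortho to the hydroxyl and para to the tether oxygen would give 2-{4-bromo-2-[(2R)-1-(3,4-dimethoxyphenyl)propan-2-yl]-5-hydroxyphenoxy}-N,N-dimethylpropanamide F6. A Stille coupling with allyltributylstannane (Pd(PPh3)4, DMF) would return to 11.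

**Further compounds**

F1 | step 2 | 4-[(1E)-1-(3,4-dimethoxyphenyl)prop-1-en-2-yl]benzene-1,3-diol | C/C(=C\c1ccc(OC)c(OC)c1)c1ccc(O)cc1O
F2 | step 6 | 1-[(2R)-1-(3,4-dimethoxyphenyl)propan-2-yl]-2-methoxy-4-(prop-2-en-1-yloxy)benzene | C[C@H](Cc1ccc(OC)c(OC)c1)c1ccc(OCC=C)cc1OC
F3 | step 6 | 4-[(2R)-1-(3,4-dimethoxyphenyl)propan-2-yl]-5-methoxy-2-(prop-2-en-1-yl)phenol | C=CCc1cc([C@H](C)Cc2ccc(OC)c(OC)c2)c(OC)cc1O
F4 | step 6 | (4S)-4-[(2R)-1-(3,4-dimethoxyphenyl)propan-2-yl]-4,5-dimethoxy-2-(prop-2-en-1-yl)cyclohexa-2,5-dien-1-one | C=CCC1=C[C@@](OC)([C@H](C)Cc2ccc(OC)c(OC)c2)C(OC)=CC1=O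
F5 | step 5 | 2-{2-[(2R)-1-(3,4-dimethoxyphenyl)propan-2-yl]-5-hydroxyphenoxy}-N,N-dimethylpropanamide | C[C@H](Cc1ccc(OC)c(OC)c1)c1ccc(O)cc1OC(C)C(=O)N(C)C
F6 | step 5 | 2-{4-bromo-2-[(2R)-1-(3,4-dimethoxyphenyl)propan-2-yl]-5-hydroxyphenoxy}-N,N-dimethylpropanamide | C[C@H](Cc1ccc(OC)c(OC)c1)c1cc(Br)c(O)cc1OC(C)C(=O)N(C)C
A1 | direct plan | (2E,5R)-6-(3,4-dimethoxyphenyl)-4-methoxy-5-methyl-2-(prop-2-en-1-yl)hex-2-enoyl chloride | ClC(=O)/C(CC=C)=C/C(OC)[C@H](C)Cc1ccc(OC)c(OC)c1
A2 | direct plan | ethynyloxytri(propan-2-yl)silane (triisopropylsiloxyacetylene) | C#CO[Si](C(C)C)(C(C)C)C(C)C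
A3 | direct plan | (6R)-6-[(2R)-1-(3,4-dimethoxyphenyl)propan-2-yl]-6-methoxy-4-(prop-2-en-1-yl)-3-[tri(propan-2-yl)silyloxy]cyclohexa-2,4-dien-1-one | C=CCC1=C[C@](OC)([C@H](C)Cc2ccc(OC)c(OC)c2)C(=O)C=C1O[Si](C(C)C)(C(C)C)C(C)C
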